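A direct plan would start from L‑tyrosinol A1 (atom labels: C1 CH–N, C2 CH2, C3 bridgehead C–OH, C4 C=O, C5 bridgehead CH, C6 CHOH, C7/C8 epoxide CH with C8 on C3, C9 CHOH).
It would acylate A1 to the amide A2 and dearomatise the phenol to the p‑quinol A3, so that ring B would come first.
It would then tie the C9 hydroxyl to one enone arm as the temporary pyran A4, epoxidise and reduce the other arm, and close ring A last by a C5–C9 aldol reaction of the keto‑aldehyde A5.
Its weakest step would be the equilibrating oxa‑Michael desymmetrisation to A4: C3 would be fixed only by a small energy gap between two cis‑fused chairs, so a mixture at the quaternary centre would be likely.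
Next would be the making and unmaking of the pyran (addition, dehydrogenation, enol‑ether hydrolysis): these operations would leave no bond in the target, and the last would free a β‑hydroxy ketone beside an epoxide that would tend to dehydrate.
Last would be the closing aldol: A5 would be an epimerisable α‑amido aldehyde, its C5 enolate would carry the C6 hydroxyl as a β‑leaving group, and C5 and C9 would be set in a reversible step.

The new plan buys ring A as 4‑aminocyclohexanone and builds ring B from propargyl bromide (C8–C7–C6). It rests on one feature: in the ring‑A enone 8, C5=C9 lies between the C1 amide on one face and the C3 propargyl group on the other. In a single operation the amide oxygen adds to C9 and C5 adds to the alkyne (C5–C6): two rings close, C9 and C5 are set, and the bridged core appears with its bridgehead ketol in place. No aldehyde, no pyran detour and no equilibrium‑controlled quaternary centre remain. Since all heteroatoms sit on exo faces and C5 is a bridgehead, one O2 molecule then supplies C6–OH and the epoxide.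

Key step: step 6

Convention: ring A = C1–C2–C3–C4–C5–C9, ring B = C3–C4–C5–C6–C7–C8; exo = the face of either ring that is turned towards C4.
Assumption: the sense of induction of lithium bis(1‑phenylethyl)amide is taken to be the one known for 4‑tert‑butylcyclohexanone, which calls for the (S,S)‑base; if it were the opposite, the (R,R)‑base would be used.

Step 1
Reactants: 1 4‑aminocyclohexanone hydrochloride; 2 (E)‑dec‑2‑enoic acid
Product: 3 (E)‑N‑(4‑oxocyclohexyl)dec‑2‑enamide
Conditions: EDC·HCl, HOBt, i‑Pr2NEt, CH2Cl2, 0 °C → rt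
Reagents that add atoms: none
Why: Carbodiimide amide coupling; the amine is freed in the presence of the active ester, so that acylation should outrun self‑condensation, and the product is achiral (mirror plane through C1 and C4).

Step 2
Reactants: 3 (E)‑N‑(4‑oxocyclohexyl)dec‑2‑enamide; 4 propargyl bromide (3‑bromoprop‑1‑yne)
Product: 5 (E)‑N‑[(1R)‑4‑oxo‑3‑(prop‑2‑yn‑1‑yl)cyclohexyl]dec‑2‑enamide (both C3 epimers, used together)
Conditions: (S,S)‑bis(1‑phenylethyl)amine·HCl (2.2 equiv), n‑BuLi (4.4 equiv), THF, −78 → 0 °C; 3, −100 °C; 4, DMPU, −78 → −40 °C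
Reagents that add atoms: none
Why: Enantioselective deprotonation with a C2‑symmetric chiral lithium amide (LiCl present; the first equivalent is used up by the N–H) removes one of the two enantiotopic axial α‑protons, and C‑alkylation of that enolate marks this α‑carbon as C3 and thereby makes C1 a stereocentre.

Step 3
Reactants: 5 (E)‑N‑[(1R)‑4‑oxo‑3‑(prop‑2‑yn‑1‑yl)cyclohexyl]dec‑2‑enamide
Product: 6 (E)‑N‑[(1R)‑4‑(tert‑butyldimethylsilyloxy)‑3‑(prop‑2‑yn‑1‑yl)cyclohex‑3‑en‑1‑yl]dec‑2‑enamide
Conditions: TBSOTf (2.2 equiv), Et3N, CH2Cl2, 0 °C → rt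
Reagents that add atoms: tert‑butyldimethylsilyl trifluoromethanesulfonate, CC(C)(C)[Si](C)(C)OS(=O)(=O)C(F)(F)F
Why: Soft enolisation under equilibrating silyl triflate/amine conditions should give the more substituted C3=C4 enol silane, which erases the C3 mixture, while the silyl imidate formed from the amide is lost on work‑up.

Step 4
Reactants: 6 (E)‑N‑[(1R)‑4‑(tert‑butyldimethylsilyloxy)‑3‑(prop‑2‑yn‑1‑yl)cyclohex‑3‑en‑1‑yl]dec‑2‑enamide
Product: 7 (E)‑N‑[(1R,3R)‑3‑(tert‑butyldimethylsilyloxy)‑4‑oxo‑3‑(prop‑2‑yn‑1‑yl)cyclohexyl]dec‑2‑enamide (OTBS cis to the amide)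
Conditions: m‑CPBA, CH2Cl2, −20 °C
Reagents that add atoms: 3‑chloroperoxybenzoic acid, OOC(=O)c1cccc(Cl)c1 (one O)
Why: Rubottom oxidation with hydrogen‑bond direction: the peracid, held by the homoallylic amide N–H as is known for N‑(cyclohex‑3‑enyl) amides, should attack C3=C4 on the face of the amide, and the 1,4‑silyl shift leaves C3–OTBS cis to nitrogen and the propargyl group on the other face.

Step 5
Reactants: 7 (E)‑N‑[(1R,3R)‑3‑(tert‑butyldimethylsilyloxy)‑4‑oxo‑3‑(prop‑2‑yn‑1‑yl)cyclohexyl]dec‑2‑enamide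
Product: 8 (E)‑N‑[(1S,5R)‑5‑(tert‑butyldimethylsilyloxy)‑4‑oxo‑5‑(prop‑2‑yn‑1‑yl)cyclohex‑2‑en‑1‑yl]dec‑2‑enamide
Conditions: IBX, toluene/DMSO (2:1), 70 °C
Reagents that add atoms: none
Why: IBX dehydrogenation of a ketone; C3 is quaternary, so C5 is the only enolisable α‑carbon and only the C5=C9 enone can form (the descriptor at C1 changes by priority only).

Step 6
Reactants: 8 (E)‑N‑[(1S,5R)‑5‑(tert‑butyldimethylsilyloxy)‑4‑oxo‑5‑(prop‑2‑yn‑1‑yl)cyclohex‑2‑en‑1‑yl]dec‑2‑enamide
Product: 10 tricyclic oxazoline ketone: 1‑(tert‑butyldimethylsilyloxy)bicyclo[3.3.1]non‑6‑en‑9‑one (C3–OTBS, C4=O, C6=C7) with a 2‑[(E)‑non‑1‑enyl]oxazoline cis‑fused on the exo face at C1 (N) and C9 (O), via cis‑fused 2‑[(E)‑non‑1‑enyl]‑5,6‑bis(tert‑butyldimethylsilyloxy)‑5‑(prop‑2‑yn‑1‑yl)‑3a,4,5,7a‑tetrahydro‑1,3‑benzoxazole 9 (not isolated)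
Conditions: TBSOTf (1.1 equiv), 2,6‑di‑tert‑butyl‑4‑methylpyridine, CH2Cl2, −78 → −20 °C; then [JohnPhosAu(NCMe)]SbF6 (5 mol %), i‑PrOH (2 equiv), rt
Reagents that add atoms: tert‑butyldimethylsilyl trifluoromethanesulfonate, CC(C)(C)[Si](C)(C)OS(=O)(=O)C(F)(F)F (its silyl group is found in 9, not in 10)
Why: Proposed new method: TBSOTf silylates the C4 carbonyl and the amide oxygen on C1 adds to the activated C9 on the face that carries nitrogen (oxazoline, 5‑exo‑trig; the pyridine only takes the N–H proton), and the enol silane 9 is then attacked at C5 by the gold‑activated alkyne (ring B, 6‑endo‑dig), after which i‑PrOH takes up the silyl group and protonates the vinyl–gold bond, so that 8 is isomerised to 10. The closest known reaction types are the silyl‑triflate‑promoted conjugate addition of neutral heteroatom nucleophiles (phosphines, sulfides, pyridines) to enones with enol‑silane trapping, the halocyclisation of cyclohex‑2‑enyl amides to cis‑fused oxazolines, and the gold(I)‑catalysed 6‑endo‑dig carbocyclisation (Conia‑ene type) of 2‑propargylcycloalkanone enol silanes to bicyclo[3.3.1]nonenones; their union as an anti oxy‑alkenylation of an enone is new. C9 is controlled by C1, because the N–C–O tether can reach the neighbouring carbon only on its own face (cis fusion), and C5 is controlled by C3, because three carbons can span C3 and C5 only on one face, which is the face opposite to the new C9–O bond. The step needs O‑addition to win over γ‑deprotonation at C1 and 6‑endo to win over 5‑exo closure: C3 is quaternary so no α′‑proton exists, the base is too hindered and too weak for C1–H, and the bulky biaryl phosphine together with the higher strain of the bicyclo[3.2.1] alternative should favour attack at the terminal alkyne carbon. Once ring B is closed C5 is a bridgehead, so the C9 oxygen can no longer be lost by β‑elimination and 10 is the sink.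

Step 7
Reactants: 10 tricyclic oxazoline ketone
Product: 12 (E)‑N‑[1,4‑dihydroxy‑9‑oxobicyclo[3.3.1]non‑6‑en‑3‑yl]dec‑2‑enamide (3‑exo amide on C1, 4‑exo hydroxyl on C9, bridgehead hydroxyl on C3), via the C1 amine bearing the C9 (E)‑dec‑2‑enoate ester 11 (not isolated)
Conditions: 48% aq HF, MeCN, 0 °C → rt; then sat. aq NaHCO3 (pH 8), rt
Reagents that add atoms: water, O (becomes the amide carbonyl oxygen)
Why: Acid hydrolysis of the 2‑oxazoline gives the O‑acyl ammonium salt while HF cleaves the silyl ether, and at pH 8 the cis‑1,2 O→N acyl shift restores the amide; no stereocentre is touched and elimination is excluded because C3 and C5 are bridgeheads.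

Step 8
Reactants: 12 (E)‑N‑[1,4‑dihydroxy‑9‑oxobicyclo[3.3.1]non‑6‑en‑3‑yl]dec‑2‑enamide
Product: 14 target, via the 6‑exo allylic hydroperoxide (E)‑N‑[6‑hydroperoxy‑1,4‑dihydroxy‑9‑oxobicyclo[3.3.1]non‑7‑en‑3‑yl]dec‑2‑enamide 13 (not isolated)
Conditions: O2, tetraphenylporphyrin (cat.), hν (visible), Ti(Oi‑Pr)4 (10 mol %), 4 Å MS, CH2Cl2, 0 °C
Reagents that add atoms: dioxygen, O=O (both O are kept)
Why: Schenck ene reaction followed by titanium‑catalysed oxygen transfer from the allylic hydroperoxide: singlet oxygen can bind only at C6 and take the pseudoaxial exo hydrogen of C8, since the other ene path would need a C5=C6 bridgehead alkene and the endo face is covered by ring A, and Ti(IV) held at the C6 oxygen then delivers the second oxygen to C7=C8 on the same exo face, so that C6, C7 and C8 are set together (the electron‑poor side‑chain alkene should stay inert).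

Compound list
1 | 4‑aminocyclohexanone hydrochloride | NC1CCC(=O)CC1.Cl | starting material
2 | (E)‑dec‑2‑enoic acid | CCCCCCC/C=C/C(=O)O | starting material
3 | (E)‑N‑(4‑oxocyclohexyl)dec‑2‑enamide | CCCCCCC/C=C/C(=O)NC1CCC(=O)CC1 | intermediate
4 | propargyl bromide | C#CCBr | starting material
5 | α‑propargyl ketone (C3 epimers) | CCCCCCC/C=C/C(=O)N[C@H]1CC(CC#C)C(=O)CC1 | intermediate
6 | tetrasubstituted enol silane | CCCCCCC/C=C/C(=O)N[C@H]1CC(CC#C)=C(O[Si](C)(C)C(C)(C)C)CC1 | intermediate
7 | α‑silyloxy ketone (C3 set) | CCCCCCC/C=C/C(=O)N[C@H]1C[C@@](CC#C)(O[Si](C)(C)C(C)(C)C)C(=O)CC1 | intermediate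
8 | ring‑A enone | CCCCCCC/C=C/C(=O)N[C@H]1C[C@@](CC#C)(O[Si](C)(C)C(C)(C)C)C(=O)C=C1 | intermediate
9 | cis‑fused oxazoline enol silane | CCCCCCC/C=C/C1=N[C@H]2C[C@@](CC#C)(O[Si](C)(C)C(C)(C)C)C(O[Si](C)(C)C(C)(C)C)=C[C@H]2O1 | intermediate
10 | tricyclic oxazoline ketone | CCCCCCC/C=C/C1=N[C@H]2C[C@@]3(O[Si](C)(C)C(C)(C)C)C(=O)[C@H](C=CC3)[C@H]2O1 | intermediate
11 | amino ester | N[C@H]1C[C@@]2(O)C(=O)[C@H](C=CC2)[C@H]1OC(=O)/C=C/CCCCCCC | intermediate
12 | dihydroxy amide alkene | CCCCCCC/C=C/C(=O)N[C@H]1C[C@@]2(O)C(=O)[C@H](C=CC2)[C@H]1O | intermediate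
13 | 6‑exo allylic hydroperoxide | CCCCCCC/C=C/C(=O)N[C@H]1C[C@@]2(O)C(=O)[C@H]([C@H](OO)C=C2)[C@H]1O | intermediate
14 | target | CCCCCCC/C=C/C(=O)N[C@H]1C[C@@]2(O)C(=O)[C@H]([C@H](O)[C@@H]3O[C@@H]32)[C@H]1O | target

Total step count: 8. Longest linear sequence: 8.

Steps most likely to fail

Step 6 (proposed new method). The silyl‑activated enone may lose the C1 proton instead of taking up the amide oxygen, the O‑addition may revert before the gold stage, or the oxazoline nitrogen may slow the catalyst. The fallback uses known reactions only, sets out from 8 and returns at 9. Weitz–Scheffer epoxidation (t‑BuOOH, DBU), which should occur anti to the amide, would give the trans‑epoxy ketone F1. BF3·OEt2 would let the amide oxygen open the epoxide at C9 with inversion (5‑exo‑tet) to the cis‑fused hydroxy oxazoline ketone F2. Acetylation would give the C5 acetate F3, and SmI2/MeOH would remove the C5 oxygen to give the oxazoline ketone F4. TBSOTf/Et3N would then give 9, which would be isolated and submitted to the gold(I) closure alone.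

Step 4. Facial selectivity may be poor if hydrogen‑bond direction does not outweigh the steric bias of the very reactive enol silane. The fallback reverses the order of bond formation at C3, sets out from 3 and returns at 8. The same chiral base with TBSOTf as the quench would give the enol silane F5. Rubottom oxidation would give the α‑silyloxy ketone F6, of which either C3 epimer serves, and IBX would give the α′‑silyloxy enone F7. The cross‑conjugated enolate of F7 (LDA; C3–H is the only α′‑proton) would be alkylated by 4 on the face away from the amide, so that C3 would be set by C–C instead of C–O bond formation.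

Step 8. The ene reaction of a cis‑disubstituted alkene that is inductively deactivated by the ketone may be slow, with sensitiser bleaching and loss of material on long irradiation. The fallback builds the same array by ionic exo‑face chemistry, sets out from 10 and returns at 14. m‑CPBA would give the 6,7‑exo‑epoxide F8. Diethylaluminium 2,2,6,6‑tetramethylpiperidide would isomerise it by syn‑elimination of the exo C8 hydrogen to the 6‑exo allylic alcohol F9. VO(acac)2/t‑BuOOH would give the protected epoxy alcohol F10. Aqueous HF and then NaHCO3, as in step 7, would lead through the amino ester F11 to 14.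

Further compounds
F1 | step 6 | trans‑epoxy ketone (C5–C9 epoxide anti to the amide) | CCCCCCC/C=C/C(=O)N[C@H]1C[C@@](CC#C)(O[Si](C)(C)C(C)(C)C)C(=O)[C@@H]2O[C@@H]21
F2 | step 6 | cis‑fused hydroxy oxazoline ketone (C5–OH trans to the C9–O bond) | CCCCCCC/C=C/C1=N[C@H]2C[C@@](CC#C)(O[Si](C)(C)C(C)(C)C)C(=O)[C@H](O)[C@H]2O1
F3 | step 6 | C5 acetate of F2 | CCCCCCC/C=C/C1=N[C@H]2C[C@@](CC#C)(O[Si](C)(C)C(C)(C)C)C(=O)[C@H](OC(C)=O)[C@H]2O1
F4 | step 6 | cis‑fused oxazoline ketone | CCCCCCC/C=C/C1=N[C@H]2C[C@@](CC#C)(O[Si](C)(C)C(C)(C)C)C(=O)C[C@H]2O1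
F5 | step 4 | enol silane of 3 (C3=C4) | CCCCCCC/C=C/C(=O)N[C@H]1CC=C(O[Si](C)(C)C(C)(C)C)CC1
F6 | step 4 | α‑silyloxy ketone (C3 epimers) | CCCCCCC/C=C/C(=O)N[C@H]1CC(O[Si](C)(C)C(C)(C)C)C(=O)CC1
F7 | step 4 | α′‑silyloxy enone (C3 epimers) | CCCCCCC/C=C/C(=O)N[C@H]1CC(O[Si](C)(C)C(C)(C)C)C(=O)C=C1
F8 | step 8 | 6,7‑exo‑epoxide of 10 | CCCCCCC/C=C/C1=N[C@H]2C[C@@]3(O[Si](C)(C)C(C)(C)C)C(=O)[C@H]([C@@H]4O[C@@H]4C3)[C@H]2O1
F9 | step 8 | 6‑exo allylic alcohol (C7=C8) | CCCCCCC/C=C/C1=N[C@H]2C[C@@]3(O[Si](C)(C)C(C)(C)C)C(=O)[C@H]([C@H](O)C=C3)[C@H]2O1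
F10 | step 8 | protected epoxy alcohol | CCCCCCC/C=C/C1=N[C@H]2C[C@@]3(O[Si](C)(C)C(C)(C)C)C(=O)[C@H]([C@H](O)[C@@H]4O[C@@H]43)[C@H]2O1
F11 | step 8 | amino ester of the epoxy triol | N[C@H]1C[C@@]2(O)C(=O)[C@H]([C@H](O)[C@@H]3O[C@@H]32)[C@H]1OC(=O)/C=C/CCCCCCC
A1 | direct plan | L‑tyrosinol | N[C@@H](Cc1ccc(O)cc1)CO
A2 | direct plan | N‑[(E)‑dec‑2‑enoyl]‑L‑tyrosinol | CCCCCCC/C=C/C(=O)N[C@@H](Cc1ccc(O)cc1)CO
A3 | direct plan | p‑quinol | CCCCCCC/C=C/C(=O)N[C@@H](CC1(O)C=CC(=O)C=C1)CO
A4 | direct plan | cis‑fused hexahydrochromenone (oxa‑Michael adduct, temporary pyran) | CCCCCCC/C=C/C(=O)N[C@H]1C[C@]2(O)C=CC(=O)C[C@@H]2OC1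
A5 | direct plan | keto‑aldehyde | CCCCCCC/C=C/C(=O)N[C@H](C=O)C[C@@]1(O)C(=O)C[C@H](O)[C@@H]2O[C@@H]21
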